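E, charged at 0.050 M into a closed, stirred flask held at constant temperature, passes to and fro into Q, D and L, while X takes E into Z by a step with no way back. The flasks differ in their charge of X, and the question is what stands as Q at 80 min.

| setting | Monday's | Saturday's | south-east | west | east | north | north-west |
|---|---|---|---|---|---|---|---|
| E | 0.050 M | 0.050 M | 0.050 M | 0.050 M | 0.050 M | 0.050 M | 0.050 M |
| X | 3.5 × 10⁻⁴ M | 0.024 M | 4.00 × 10⁻⁴ M | 0.00120 M | 0.00300 M | 0.0100 M | 0.0300 M |
| remark | run made earlier | run made earlier |  |  |  |  |  |
| time |  |  | 80 min | 80 min | 80 min | 80 min | 80 min |

| run | time / min | Q / % |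
|---|---|---|
| Monday's | 12.0 | 39.7 |
| Monday's | 25.0 | 41.3 |
| Monday's | 40.0 | 39.9 |
| Monday's | 50.0 | 39.5 |
| Monday's | 60.0 | 39.9 |
| Monday's | 80.0 | 39.3 |
| Saturday's | 6.00 | 29.4 |
| Saturday's | 10.0 | 33.4 |
| Saturday's | 20.0 | 34.4 |
| Saturday's | 30.0 | 35.4 |
| Saturday's | 50.0 | 30.1 |
| Saturday's | 80.0 | 28.6 |

(scatter of a reading: 1 percentage point)

* amount of Q at the end, in percent of the E charged for south-east, west, east, north, north-west, in this order
* how that number moves from the first to the last of them (rises all the way / rises, then falls / hardly changes / falls, then rises / falls all the way)

- the earlier runs were read with a standard deviation of 1 percentage point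
- steps under discussion: E <-> D; E + X -> Z; E <-> Q; E <-> L
- "hardly changes" means that all values lie within two and a half points (for a concentration: within two and a half percent of the largest)

Two runs seem not to go together. Monday's Q lies between 39.3% and 41.3% with no trend beyond the scatter, as if X did nothing, yet Saturday's flask, with 68.6 times Monday's X, ends lower, at 28.6%. The loss can be reckoned as a correction to a base level of Q.

1. The mean of Monday's readings gives that base level, 39.9%.

2. Saturday's last reading, taken at the asked time, 80.0 min, is 0.717 of that base. This gives the drain coefficient, 11.8 L mol⁻¹, the fraction of the base level of Q lost by that time per mole per litre of X charged. It is a reading and carries the scatter, and its proportionality to X is assumed here.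

3. On Monday's charge the coefficient takes off 0.17 percentage points, less than the scatter of 1 point, so Monday's flask can hide a loss that Saturday's flask shows.

4. X is the limiting reagent, and the coefficient has each unit of X charged costing 0.590 of a unit of the E charged. The base level times one minus the correction then gives, from south-east to north-west in the asked order, 39.7%, 39.4%, 38.5%, 35.2% and 25.8%.

The forecast, which takes a loss that “fits second-order loss”, gives 39.8%, 39.4%, 38.4%, 34.8% and 25.9%, so that Q falls all the way, and it differs from this reckoning by 0.40 points at north.

The flasks give 39.3%, 38.8%, 37.9%, 34.5% and 26.2%, so Q falls all the way, and at north the reckoning stands 0.70 points above the flask.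

    E ⇌ D (K = 2.45, k = 7.45 × 10⁻⁴ s⁻¹)
    E + X → Z (k = 0.0267 L mol⁻¹ s⁻¹)
    E ⇌ Q (K = 2.95, k = 0.00190 s⁻¹)
    E ⇌ L (K = 1.40, k = 0.00148 s⁻¹)

In south-east, E passes into Q with a forward half-life of 6.1 min at 2.37 min, whereas the step to Z, reckoned forward with X at its charge, has a half-life of 1080 min, which is 177 times longer. In north-west the same reckoning gives 14.4 min, still longer than the 6.08 min that the constant of the forward passage into Q gives. The drain coefficient times the charge of X gives 0.473% of the E charged lost in south-east, where Z stands at 0.537% at 80.0 min, and 35.5% in north-west, where Z stands at 33.7% at 80.0 min.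

The earlier runs and the new flask stem from a simulated flask on assumed constants, noise included.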